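**Retrosynthetic overview**

1. Target 30 ⇒ (remove the C3 and C9 esters) 9α‑hydroxy‑8‑ketone ⇒ Δ9(10)‑en‑8‑one 20; dissolving‑metal reduction sets 10α‑H, enol‑ether oxidation puts oxygen on C9.
2. 20 ⇒ oxygen‑bridged ketone 19: β‑elimination of the C10–O bond unveils C3–OH and the enone. The C8 ketone comes from a carbinol; a temporary C6 ketone is excised by Barton–McCombie deoxygenation.
3. Enabling feature: in ring A the C3 oxygen and the C10 hydrogen are 1,4‑cis and C1–C2 between them is unfunctionalised, so C3–C2–C1–C10 plus the C3 oxygen is a furan whose ring oxygen bridges C3 and C10. C4/C5 with their cis methyls C15/C14 are the alkene of an (E)‑2‑methylbut‑2‑enoyl unit.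
4. Key disconnection: C3–C4 (together with C5–C10) by an intramolecular furan Diels–Alder reaction of open‑chain ketone 12. Rings A and B form together in this one step; before it, ring B is only a four‑atom tether.
5. 12 ⇒ syn boron aldol (C7–C8) of dienone 6 with 2‑(furan‑2‑yl)acetaldehyde 8; 6 ⇒ tigloyl chloride + 2‑methylallylmagnesium chloride.

Key step: step 6

Convention: eremophilane numbering (C1–C10 decalin; C11–C13 isopropenyl on C7; C14 methyl on C5; C15 methyl on C4); β is the face of C14. All bicyclic compounds carry 4β‑CH3, 5β‑CH3 and 7α‑isopropenyl.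

Assumption: the Z enol borinate from (−)‑Ipc2BOTf (ligands from (+)‑α‑pinene) is taken to add to the Si face of aldehyde 8; if the sense is the opposite, the enantiomeric reagent is used.

**Route**

Step 1
Reactants: 1 (E)-2-methylbut-2-enoyl chloride (tigloyl chloride); 2 N,O-dimethylhydroxylamine hydrochloride
Product: 3 (E)-N-methoxy-N,2-dimethylbut-2-enamide
Conditions: pyridine (2.2 equiv), CH2Cl2, 0 °C → rt
Reagents that add atoms: none
Why: Acylation of the amine by the acid chloride (Weinreb amide formation) should proceed without touching the trisubstituted (E)-alkene.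

Step 2
Reactants: 3 (E)-N-methoxy-N,2-dimethylbut-2-enamide; 4 2-methylallylmagnesium chloride
Product: 6 (E)-3,6-dimethylhepta-2,6-dien-4-one, via chloromagnesium hemiaminal 5 (not isolated)
Conditions: THF, −78 → 0 °C; cold aq. NH4Cl
Reagents that add atoms: none
Why: Weinreb ketone synthesis: the allylic Grignard reagent adds 1,2 and the N-methoxy chelate 5 survives until the cold work-up, so no second addition occurs and the β,γ-unsaturated ketone is released under conditions too mild to conjugate it.

Step 3
Reactants: 7 2-(furan-2-yl)ethanol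
Product: 8 2-(furan-2-yl)acetaldehyde
Conditions: Dess–Martin periodinane, NaHCO3, CH2Cl2, 0 °C; used at once
Reagents that add atoms: none
Why: Dess–Martin oxidation under buffered, non-basic conditions should stop at the enolisable aldehyde, which is carried on at once because it polymerises on storage.

Step 4
Reactants: 6 (E)-3,6-dimethylhepta-2,6-dien-4-one; 8 2-(furan-2-yl)acetaldehyde
Product: 11 (2E,5S,6R)-7-(furan-2-yl)-6-hydroxy-3-methyl-5-(prop-1-en-2-yl)hept-2-en-4-one, via Z enol diisopinocampheylborinate 9 (not isolated), via boron aldolate 10 (not isolated)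
Conditions: (−)-Ipc2BOTf, i-Pr2NEt, CH2Cl2, −78 °C; then 8, −78 → −20 °C; H2O2, MeOH, pH 7 buffer, 0 °C
Reagents that add atoms: none
Why: Boron aldol reaction through a chair Zimmerman–Traxler transition state: the only enolisable position of 6 (the doubly activated methylene) gives the Z enol borinate 9, which adds through its α-carbon to give the 5,6-syn adduct, and the isopinocampheyl ligands choose the aldehyde Si face, setting C7 (S) and C8 (R) of the later skeleton.

Step 5
Reactants: 11 (2E,5S,6R)-7-(furan-2-yl)-6-hydroxy-3-methyl-5-(prop-1-en-2-yl)hept-2-en-4-one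
Product: 12 (2E,5S,6R)-6-(tert-butyldimethylsilyloxy)-7-(furan-2-yl)-3-methyl-5-(prop-1-en-2-yl)hept-2-en-4-one
Conditions: t-BuMe2SiOTf, 2,6-lutidine, CH2Cl2, −78 °C
Reagents that add atoms: tert-butyldimethylsilyl trifluoromethanesulfonate, CC(C)(C)[Si](C)(C)OS(=O)(=O)C(F)(F)F
Why: Silylation with the silyl triflate at −78 °C protects the β-hydroxyl without retro-aldol or elimination and supplies the bulky, equatorial-seeking group that later steers the cycloaddition.

Step 6
Reactants: 12 (2E,5S,6R)-6-(tert-butyldimethylsilyloxy)-7-(furan-2-yl)-3-methyl-5-(prop-1-en-2-yl)hept-2-en-4-one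
Product: 13 8β-(tert-butyldimethylsilyloxy)-3α,10α-epoxyeremophila-1,11-dien-6-one
Conditions: MeAlCl2 (1.1 equiv), CH2Cl2, −78 °C; quenched cold with Et3N, then aq. NaHCO3
Reagents that add atoms: none
Why: MeAlCl2 bound to the C6 carbonyl lowers the LUMO of the (E)-enone, and the furan is dearomatised in an asynchronous, concerted [4+2] addition in which its free α-carbon C3 bonds to the enone β-carbon C4 ahead of C10–C5; the closest known reaction type is the Lewis-acid-promoted intramolecular furan Diels–Alder reaction of furans tethered through four atoms to an enone carbonyl, which gives oxygen-bridged decalones at −78 °C. Ring A closes as the six-membered [4+2] ring (a 7-oxabicyclo[2.2.1]heptene) and ring B closes as a six-membered ring through the C9–C8–C7–C6 tether, which should span the bicycle on the exo side (syn to the oxygen bridge). The oxygen bridge fixes C3–O and C10–O cis (both α), and suprafacial addition to the (E)-alkene with the tether exo puts C15 and C14 cis and endo (both β), so that C3–O/C4–CH3 are trans and the C4/C5 methyls cis as in the target; C10–O is later replaced by H on the same face. The absolute sense is set by C7 and C8, since only one diastereoface lets the forming ring B be a chair with isopropenyl and silyloxy both equatorial. The step needs exo-tether and π-facial selectivity, secured by the short tether and the trans-diequatorial C7/C8 pair, and it needs the equilibrium on the adduct side, secured by the low temperature, the substituted tether (reactive-rotamer effect) and the immediate saturation of C1=C2 in step 7.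

Step 7
Reactants: 13 8β-(tert-butyldimethylsilyloxy)-3α,10α-epoxyeremophila-1,11-dien-6-one
Product: 14 8β-(tert-butyldimethylsilyloxy)-3α,10α-epoxyeremophil-11-en-6-one
Conditions: KO2CN=NCO2K, AcOH, MeOH, 0 °C → rt
Reagents that add atoms: none
Why: Diimide reduction (concerted syn transfer of H2) is strongly accelerated by the strain of the oxanorbornene C1=C2 bond, so it should saturate this bond alone, leave the 1,1-disubstituted isopropenyl group and the ketone, and close the cycloreversion pathway.

Step 8
Reactants: 14 8β-(tert-butyldimethylsilyloxy)-3α,10α-epoxyeremophil-11-en-6-one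
Product: 15 8β-(tert-butyldimethylsilyloxy)-3α,10α-epoxyeremophil-11-en-6-ol (C6 epimers)
Conditions: NaBH4, MeOH, 0 °C → rt
Reagents that add atoms: none
Why: Hydride reduction of the isolated C6 ketone; the configuration of the new carbinol is irrelevant because C6 becomes a methylene in step 10.

Step 9
Reactants: 15 8β-(tert-butyldimethylsilyloxy)-3α,10α-epoxyeremophil-11-en-6-ol
Product: 16 O-phenyl thionocarbonate of 15 at C6
Conditions: PhOC(S)Cl, pyridine, DMAP (cat.), MeCN, rt
Reagents that add atoms: O-phenyl chlorothionoformate, S=C(Cl)Oc1ccccc1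
Why: Thioacylation of the neopentyl-type alcohol under non-basic conditions (first half of a Barton–McCombie deoxygenation) avoids the 1,3 oxygen-to-oxygen silyl migration that an alkoxide would allow.

Step 10
Reactants: 16 O-phenyl thionocarbonate of 15
Product: 17 8β-(tert-butyldimethylsilyloxy)-3α,10α-epoxyeremophil-11-ene
Conditions: Bu3SnH (0.5 M), AIBN (cat.), toluene, 80 °C
Reagents that add atoms: none
Why: Barton–McCombie deoxygenation: the stannyl radical adds to C=S, the C6–O bond fragments, and the secondary C6 radical is reduced by the concentrated tin hydride faster than it can attack the homoallylic isopropenyl group.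

Step 11
Reactants: 17 8β-(tert-butyldimethylsilyloxy)-3α,10α-epoxyeremophil-11-ene
Product: 18 3α,10α-epoxyeremophil-11-en-8β-ol
Conditions: Bu4NF, THF, rt → 45 °C
Reagents that add atoms: none
Why: Fluoride-mediated desilylation frees the C8 hydroxyl; no base-sensitive group is present at this stage.

Step 12
Reactants: 18 3α,10α-epoxyeremophil-11-en-8β-ol
Product: 20 3α-hydroxyeremophila-9,11-dien-8-one, via bridged ketone 19 (not isolated)
Conditions: Dess–Martin periodinane, NaHCO3, CH2Cl2, 0 °C → rt; then DBU (0.2 equiv), 0 °C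
Reagents that add atoms: none
Why: Dess–Martin oxidation gives the β-alkoxy ketone 19, whose C9 enolate expels the C10–O bond that stands axial on ring B (E1cB β-elimination, driven by release of bicyclic strain and by conjugation), unveiling the C3 hydroxyl and the enone; C10 becomes trigonal and no stereocentre is formed.

Step 13
Reactants: 20 3α-hydroxyeremophila-9,11-dien-8-one
Product: 21 3α-(tert-butyldimethylsilyloxy)eremophila-9,11-dien-8-one
Conditions: t-BuMe2SiCl, imidazole, DMF, rt
Reagents that add atoms: tert-butyldimethylsilyl chloride, CC(C)(C)[Si](C)(C)Cl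
Why: Silylation of the equatorial C3 hydroxyl gives an ether that survives the dissolving-metal step, which the final C3 ester would not.

Step 14
Reactants: 21 3α-(tert-butyldimethylsilyloxy)eremophila-9,11-dien-8-one
Product: 23 3α-(tert-butyldimethylsilyloxy)-8-(trimethylsilyloxy)-10αH-eremophila-8,11-diene, via lithium enolate 22 (not isolated)
Conditions: Li, NH3(l)/THF, t-BuOH (1 equiv), −78 °C; isoprene; NH3 off; Me3SiCl, Et3N, THF, −78 → 0 °C
Reagents that add atoms: chlorotrimethylsilane, C[Si](C)(C)Cl
Why: Dissolving-metal (Birch-type) enone reduction: the β-carbanion at C10 is protonated axially from the α-face, opposite the axial C14 methyl, to give the trans ring fusion (10α-H), and the regiodefined C8–C9 enolate 22 is trapped on oxygen; the isolated isopropenyl alkene and the silyl ether are inert.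

Step 15
Reactants: 23 3α-(tert-butyldimethylsilyloxy)-8-(trimethylsilyloxy)-10αH-eremophila-8,11-diene
Product: 26 3α-(tert-butyldimethylsilyloxy)-9α-hydroxy-10αH-eremophil-11-en-8-one, via silyloxy epoxide 24 (not isolated), via silyloxy ketone 25 (not isolated)
Conditions: m-CPBA (1.05 equiv), NaHCO3, CH2Cl2, −20 °C; then citric acid, MeOH, 0 °C
Reagents that add atoms: 3-chloroperoxybenzoic acid, OOC(=O)c1cccc(Cl)c1
Why: Rubottom oxidation: the electron-rich enol ether is epoxidised in preference to the isopropenyl group and from the α-face, because the β-face of C9 is blocked by the 1,3-diaxial C14 methyl; ring opening with 1,4-silyl shift and mild acid give the equatorial 9α-hydroxy ketone.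

Step 16
Reactants: 26 3α-(tert-butyldimethylsilyloxy)-9α-hydroxy-10αH-eremophil-11-en-8-one; 1 (E)-2-methylbut-2-enoyl chloride
Product: 27 3α-(tert-butyldimethylsilyloxy)-9α-[(E)-2-methylbut-2-enoyloxy]-10αH-eremophil-11-en-8-one
Conditions: pyridine, DMAP, CH2Cl2, 0 °C → rt
Reagents that add atoms: none
Why: DMAP-catalysed acylation of the α-ketol hydroxyl with the (E)-acid chloride; any epimerisation at C9 under the basic conditions can only favour the wanted equatorial ester.

Step 17
Reactants: 27 3α-(tert-butyldimethylsilyloxy)-9α-[(E)-2-methylbut-2-enoyloxy]-10αH-eremophil-11-en-8-one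
Product: 28 3α-hydroxy-9α-[(E)-2-methylbut-2-enoyloxy]-10αH-eremophil-11-en-8-one
Conditions: HF·pyridine, THF, 0 °C → rt
Reagents that add atoms: none
Why: Fluoride cleavage of the secondary silyl ether under buffered acidic conditions that leave the ester, the α-acyloxy ketone and the isopropenyl group intact.

Step 18
Reactants: 28 3α-hydroxy-9α-[(E)-2-methylbut-2-enoyloxy]-10αH-eremophil-11-en-8-one; 29 3-methylbut-2-enoic acid
Product: 30 3α-(3-methylbut-2-enoyloxy)-9α-[(E)-2-methylbut-2-enoyloxy]-10αH-eremophil-11-en-8-one (CNP0164025.1)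
Conditions: DCC, DMAP, CH2Cl2, 0 °C → rt
Reagents that add atoms: none
Why: Steglich esterification of the equatorial C3 alcohol; carbodiimide activation of the free acid avoids the vinylketene pathway that would deconjugate the 3-methylbut-2-enoyl group.

**Compound list**

1 | (E)-2-methylbut-2-enoyl chloride | C/C=C(\C)C(=O)Cl | starting material
2 | N,O-dimethylhydroxylamine hydrochloride | CNOC.Cl | starting material
3 | (E)-N-methoxy-N,2-dimethylbut-2-enamide | C/C=C(\C)C(=O)N(C)OC | intermediate
4 | 2-methylallylmagnesium chloride | C=C(C)C[Mg]Cl | starting material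
5 | chloromagnesium hemiaminal from 3 and 4 | C/C=C(\C)C(O[Mg]Cl)(CC(C)=C)N(C)OC | intermediate
6 | (E)-3,6-dimethylhepta-2,6-dien-4-one | C/C=C(\C)C(=O)CC(C)=C | intermediate
7 | 2-(furan-2-yl)ethanol | OCCc1ccco1 | starting material
8 | 2-(furan-2-yl)acetaldehyde | O=CCc1ccco1 | intermediate
9 | Z enol diisopinocampheylborinate of 6 | C=C(C)/C=C(\OB([C@@H]1C[C@@H]2C[C@H]([C@H]1C)C2(C)C)[C@@H]1C[C@@H]2C[C@H]([C@H]1C)C2(C)C)/C(C)=C/C | intermediate
10 | diisopinocampheylboron aldolate of 11 | C/C=C(\C)C(=O)[C@@H](C(C)=C)[C@H](OB([C@@H]1C[C@@H]2C[C@H]([C@H]1C)C2(C)C)[C@@H]1C[C@@H]2C[C@H]([C@H]1C)C2(C)C)Cc1ccco1 | intermediate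
11 | (2E,5S,6R)-7-(furan-2-yl)-6-hydroxy-3-methyl-5-(prop-1-en-2-yl)hept-2-en-4-one | C/C=C(\C)C(=O)[C@@H](C(C)=C)[C@H](O)Cc1ccco1 | intermediate
12 | (2E,5S,6R)-6-(tert-butyldimethylsilyloxy)-7-(furan-2-yl)-3-methyl-5-(prop-1-en-2-yl)hept-2-en-4-one | C/C=C(\C)C(=O)[C@@H](C(C)=C)[C@H](O[Si](C)(C)C(C)(C)C)Cc1ccco1 | intermediate
13 | 8β-(tert-butyldimethylsilyloxy)-3α,10α-epoxyeremophila-1,11-dien-6-one (4β,5β-dimethyl, 7α-isopropenyl) | C[C@H]1[C@H]2C=C[C@@]3(O2)C[C@@H](O[Si](C)(C)C(C)(C)C)[C@H](C(C)=C)C(=O)[C@]13C | intermediate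
14 | 8β-(tert-butyldimethylsilyloxy)-3α,10α-epoxyeremophil-11-en-6-one | C[C@H]1[C@H]2CC[C@@]3(O2)C[C@@H](O[Si](C)(C)C(C)(C)C)[C@H](C(C)=C)C(=O)[C@]13C | intermediate
15 | 8β-(tert-butyldimethylsilyloxy)-3α,10α-epoxyeremophil-11-en-6-ol (C6 epimers; centre removed in step 10) | C[C@H]1[C@H]2CC[C@@]3(O2)C[C@@H](O[Si](C)(C)C(C)(C)C)[C@H](C(C)=C)C(O)[C@]13C | intermediate
16 | O-phenyl thionocarbonate of 15 at C6 | C[C@H]1[C@H]2CC[C@@]3(O2)C[C@@H](O[Si](C)(C)C(C)(C)C)[C@H](C(C)=C)C(OC(=S)Oc4ccccc4)[C@]13C | intermediate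
17 | 8β-(tert-butyldimethylsilyloxy)-3α,10α-epoxyeremophil-11-ene | C[C@H]1[C@H]2CC[C@@]3(O2)C[C@@H](O[Si](C)(C)C(C)(C)C)[C@H](C(C)=C)C[C@]13C | intermediate
18 | 3α,10α-epoxyeremophil-11-en-8β-ol | C[C@H]1[C@H]2CC[C@@]3(O2)C[C@@H](O)[C@H](C(C)=C)C[C@]13C | intermediate
19 | 3α,10α-epoxyeremophil-11-en-8-one | C[C@H]1[C@H]2CC[C@@]3(O2)CC(=O)[C@H](C(C)=C)C[C@]13C | intermediate
20 | 3α-hydroxyeremophila-9,11-dien-8-one | C=C(C)[C@@H]1C[C@]2(C)[C@@H](C)[C@H](O)CCC2=CC1=O | intermediate
21 | 3α-(tert-butyldimethylsilyloxy)eremophila-9,11-dien-8-one | C=C(C)[C@@H]1C[C@]2(C)[C@@H](C)[C@H](O[Si](C)(C)C(C)(C)C)CCC2=CC1=O | intermediate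
22 | lithium 8(9)-enolate of the 10αH ketone | C=C(C)[C@@H]1C[C@]2(C)[C@@H](C)[C@H](O[Si](C)(C)C(C)(C)C)CC[C@H]2C=C1[O-].[Li+] | intermediate
23 | 3α-(tert-butyldimethylsilyloxy)-8-(trimethylsilyloxy)-10αH-eremophila-8,11-diene | C=C(C)[C@@H]1C[C@]2(C)[C@@H](C)[C@H](O[Si](C)(C)C(C)(C)C)CC[C@H]2C=C1O[Si](C)(C)C | intermediate
24 | 8α,9α-epoxy-3α-(tert-butyldimethylsilyloxy)-8β-(trimethylsilyloxy)-10αH-eremophil-11-ene | C=C(C)[C@@H]1C[C@]2(C)[C@@H](C)[C@H](O[Si](C)(C)C(C)(C)C)CC[C@H]2[C@@H]3O[C@]13O[Si](C)(C)C | intermediate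
25 | 3α-(tert-butyldimethylsilyloxy)-9α-(trimethylsilyloxy)-10αH-eremophil-11-en-8-one | C=C(C)[C@@H]1C[C@]2(C)[C@@H](C)[C@H](O[Si](C)(C)C(C)(C)C)CC[C@H]2[C@H](O[Si](C)(C)C)C1=O | intermediate
26 | 3α-(tert-butyldimethylsilyloxy)-9α-hydroxy-10αH-eremophil-11-en-8-one | C=C(C)[C@@H]1C[C@]2(C)[C@@H](C)[C@H](O[Si](C)(C)C(C)(C)C)CC[C@H]2[C@H](O)C1=O | intermediate
27 | 3α-(tert-butyldimethylsilyloxy)-9α-[(E)-2-methylbut-2-enoyloxy]-10αH-eremophil-11-en-8-one | C=C(C)[C@@H]1C[C@]2(C)[C@@H](C)[C@H](O[Si](C)(C)C(C)(C)C)CC[C@H]2[C@H](OC(=O)/C(C)=C/C)C1=O | intermediate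
28 | 3α-hydroxy-9α-[(E)-2-methylbut-2-enoyloxy]-10αH-eremophil-11-en-8-one | C=C(C)[C@@H]1C[C@]2(C)[C@@H](C)[C@H](O)CC[C@H]2[C@H](OC(=O)/C(C)=C/C)C1=O | intermediate
29 | 3-methylbut-2-enoic acid | CC(C)=CC(=O)O | starting material
30 | (3R,4R,5R,7S,9S,10R)-3-(3-methylbut-2-enoyloxy)-9-[(E)-2-methylbut-2-enoyloxy]eremophil-11-en-8-one | C=C(C)[C@@H]1C[C@]2(C)[C@@H](C)[C@H](OC(=O)C=C(C)C)CC[C@H]2[C@H](OC(=O)/C(C)=C/C)C1=O | target

**Step count and risks**

Total steps: 18. Longest linear sequence: 17 steps (1, 2, 4–18, from tigloyl chloride).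

Steps most likely to fail:

Step 6. What may go wrong: cycloreversion of the congested adduct (two adjacent fully substituted carbons) may outrun its capture, and the Lewis acid may ionise the bridging ether of the adduct. Fallback, changing the activation from a neutral enone–Lewis acid complex to a cationic dienophile (ionic Diels–Alder reaction): setting out from 12, 1,2-bis(trimethylsilyloxy)ethane and Me3SiOTf (cat.) in CH2Cl2 at −78 °C should give the 1,3-dioxolane of ketone 12 F1. Under the same acid one C–O bond ionises to the open 2-(trimethylsilyloxy)ethyl oxocarbenium triflate F2, an alkoxy-stabilised allyl cation that should add to the furan at a temperature where cycloreversion is frozen. Ring closure of the adduct cation gives the 1,3-dioxolane of cycloadduct 13 F3, which has no carbonyl for an acid to re-activate. Diimide as in step 7 gives the 1,3-dioxolane of ketone 14 F4, and PPTS in wet acetone returns to the route at 14.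

Step 4. What may go wrong: loss of the labile aldehyde by self-condensation during slow borinate addition, insufficient reagent control of the aldehyde face (erosion of enantiopurity), and bond formation at the γ-terminus of the dienyl borinate. Fallback, changing from reagent control to auxiliary control with separable diastereomers (Evans aldol): setting out from 8, (S)-4-benzyl-3-(3-methylbut-3-enoyl)oxazolidin-2-one F5 is made from 3-methylbut-3-enoic acid (t-BuCOCl, Et3N; then lithiated (S)-4-benzyloxazolidin-2-one). Bu2BOTf and i-Pr2NEt convert it into the Z dibutylboron enolate F6, which adds to 8 to give the boron aldolate F7 and, after H2O2 work-up, the syn aldol imide F8 with the same (S) and (R) centres as 11. Dimethylaluminium N-methoxy-N-methylamide F9 (from Me3Al and MeNHOMe·HCl) transamidates it to the hydroxy Weinreb amide F10, and t-BuMe2SiOTf/2,6-lutidine gives the silyloxy Weinreb amide F11. (Z)-But-2-en-2-yllithium F12 (from (E)-2-bromobut-2-ene and t-BuLi at −78 °C, with retention) adds to give the lithium hemiaminal F13, which collapses on work-up and returns to the route at 12.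

Step 12. What may go wrong: the ketone may also enolise towards C7 under the amine base, so that the isopropenyl double bond migrates into conjugation (and C7 is scrambled) in competition with the wanted C9 deprotonation and β-elimination. Fallback, thermodynamic convergence followed by kinetic deconjugation instead of trying to outrun the isomerisation: setting out from 18, the oxidation is followed by DBU at rt until all material has converged on 3α-hydroxyeremophila-7(11),9-dien-8-one F14. LiN(i-Pr)2 (2.2 equiv, THF, −78 °C) removes an isopropylidene methyl proton to give the dilithium dienolate F15. Inverse quench into AcOH/THF at −78 °C should protonate the α-carbon C7 kinetically and axially (deconjugative protonation, as for pulegone-type enones), placing the isopropenyl group equatorial and returning to the route at 20.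

**Further compounds**

F1 | step 6 | 1,3-dioxolane of ketone 12 | C/C=C(\C)C1(OCCO1)[C@@H](C(C)=C)[C@H](O[Si](C)(C)C(C)(C)C)Cc1ccco1
F2 | step 6 | open 2-(trimethylsilyloxy)ethyl oxocarbenium triflate from F1 | C/C=C(\C)C(=[O+]CCO[Si](C)(C)C)[C@@H](C(C)=C)[C@H](O[Si](C)(C)C(C)(C)C)Cc1ccco1.[O-]S(=O)(=O)C(F)(F)F
F3 | step 6 | 1,3-dioxolane of cycloadduct 13 | C[C@H]1[C@H]2C=C[C@@]3(O2)C[C@@H](O[Si](C)(C)C(C)(C)C)[C@H](C(C)=C)C4(OCCO4)[C@]13C
F4 | step 6 | 1,3-dioxolane of ketone 14 | C[C@H]1[C@H]2CC[C@@]3(O2)C[C@@H](O[Si](C)(C)C(C)(C)C)[C@H](C(C)=C)C4(OCCO4)[C@]13C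
F5 | step 4 | (S)-4-benzyl-3-(3-methylbut-3-enoyl)oxazolidin-2-one | C=C(C)CC(=O)N1C(=O)OC[C@@H]1Cc1ccccc1
F6 | step 4 | Z dibutylboron enolate of F5 | C=C(C)/C=C(\OB(CCCC)CCCC)N1C(=O)OC[C@@H]1Cc1ccccc1
F7 | step 4 | dibutylboron aldolate of F8 | C=C(C)[C@@H]([C@H](OB(CCCC)CCCC)Cc1ccco1)C(=O)N1C(=O)OC[C@@H]1Cc1ccccc1
F8 | step 4 | (S)-4-benzyl-3-[(2S,3R)-4-(furan-2-yl)-3-hydroxy-2-(prop-1-en-2-yl)butanoyl]oxazolidin-2-one | C=C(C)[C@@H]([C@H](O)Cc1ccco1)C(=O)N1C(=O)OC[C@@H]1Cc1ccccc1
F9 | step 4 | dimethylaluminium N-methoxy-N-methylamide | CON(C)[Al](C)C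
F10 | step 4 | (2S,3R)-4-(furan-2-yl)-3-hydroxy-N-methoxy-N-methyl-2-(prop-1-en-2-yl)butanamide | C=C(C)[C@@H]([C@H](O)Cc1ccco1)C(=O)N(C)OC
F11 | step 4 | (2S,3R)-3-(tert-butyldimethylsilyloxy)-4-(furan-2-yl)-N-methoxy-N-methyl-2-(prop-1-en-2-yl)butanamide | C=C(C)[C@@H]([C@H](O[Si](C)(C)C(C)(C)C)Cc1ccco1)C(=O)N(C)OC
F12 | step 4 | (Z)-but-2-en-2-yllithium | C/C=C(\C)[Li]
F13 | step 4 | lithium hemiaminal from F11 and F12 | C/C=C(\C)C(O[Li])([C@@H](C(C)=C)[C@H](O[Si](C)(C)C(C)(C)C)Cc1ccco1)N(C)OC
F14 | step 12 | 3α-hydroxyeremophila-7(11),9-dien-8-one | CC(C)=C1C[C@]2(C)[C@@H](C)[C@H](O)CCC2=CC1=O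
F15 | step 12 | dilithium alkoxide dienolate of F14 | C=C(C)C1C[C@]2(C)[C@@H](C)[C@H]([O-])CCC2=CC=1[O-].[Li+].[Li+]
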